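A direct plan would start from luteolin A1, would mask its ring-B catechol as the diphenylmethylene ketal A2, would sulfate the 7-OH to the tetrabutylammonium 7-monosulfate A3, would then oxidise the C6–H bond of the intact flavone to a second sulfooxy group in the protected 6,7-disulfate A4 and would finally take the ketal off. Its weakest steps would be:
- the C6–H sulfooxylation, which would have no precedent on a flavone, would have to choose C6 over C8 and would act on a ring that over-oxidises easily;
- the catechol ketalisation, which would need about 175 °C on a tetraphenol and would be likely to stop short of clean conversion;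
- the ketal hydrogenolysis on a dianionic bis-sulfate, where slow cleavage of the hindered C–O bonds would compete with reduction of the C2=C3 bond and with loss of sulfate.

**New strategy.** Ring A is read as a reduced 2,6-dialkoxy-1,4-benzoquinone: O6 and the ring oxygen O1 (on C8a) are para, and C4a and C8 are the two equivalent CH carbons of that quinone. The route rests on the C4–C4a bond, made by light-driven union of the formyl carbon of an arylpropynal with a quinone CH carbon, two electrophilic carbons joined through a radical pair. The hydroquinone OH set free para to O6 then closes O1–C2 of ring C. One operation gives the complete 5,6,7-trioxygenated flavone with O6 already in place, so no C–H oxygenation on a flavone, no luteolin and no catechol ketal occur; both sulfates enter by plain O-sulfation of a 6,7-diol.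

Key step: step 3

Assumption: the drawn free bis(hydrogen sulfate) is taken as the form wanted; it would be generated from the stable disodium salt only in the last operation and kept cold.

**Step 1**
Reactants: 1 4-bromocatechol (4-bromobenzene-1,2-diol)
Product: 2 4-bromo-1,2-phenylene bis(2,2-dimethylpropanoate)
Conditions: PivCl (2.4 equiv), Et3N (3 equiv), DMAP (5 mol%), CH2Cl2, 0 → 23 °C
Reagents that add atoms: pivaloyl chloride, CC(C)(C)C(=O)Cl
Why: DMAP-catalysed O-acylation of both phenols; pivalates are chosen for ring B because they have no weak C–H bond, make the aryl group a poor electron donor in the photochemical step, should tolerate BBr3, and leave under base that aryl sulfates withstand; no stereocentre.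

**Step 2**
Reactants: 2 4-bromo-1,2-phenylene bis(2,2-dimethylpropanoate); 3 3,3-diethoxyprop-1-yne
Product: 5 4-(3-oxoprop-1-yn-1-yl)-1,2-phenylene bis(2,2-dimethylpropanoate), via diethyl acetal 4 (not isolated)
Conditions: PdCl2(PPh3)2 (3 mol%), CuI (5 mol%), Et3N–THF (1:2), 60 °C; filter, concentrate; TsOH·H2O (10 mol%), acetone–H2O (10:1), 23 → 40 °C
Reagents that add atoms: water, O
Why: Sonogashira coupling of the acyloxy-activated aryl bromide with the acetal-protected propynal (the free ynal would add the amine), then acid-catalysed acetal hydrolysis, which spares aryl pivalates; no stereocentre.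

**Step 3**
Reactants: 5 4-(3-oxoprop-1-yn-1-yl)-1,2-phenylene bis(2,2-dimethylpropanoate); 6 2,6-dimethoxy-1,4-benzoquinone
Product: 8 4-(6-hydroxy-5,7-dimethoxy-4-oxo-4H-chromen-2-yl)-1,2-phenylene bis(2,2-dimethylpropanoate), via acylhydroquinone 7 (not isolated)
Conditions: 6 (1.3 equiv), PhCF3–MeCN (3:1), 0.02 M in 5, argon, 405 nm LEDs, 20 °C; concentrate; TfOH (20 mol%), CH2Cl2, 0 → 23 °C
Reagents that add atoms: none
Why: Light absorbed only by quinone 6 gives its triplet, which abstracts the formyl hydrogen of 5; the semiquinone–alkynoyl radical pair (an alkynoyl radical cannot lose CO) couples at an unsubstituted ring carbon of 6, or the acyl radical adds there to ground-state 6, and enolisation gives acylhydroquinone 7, so that the formyl carbon and a quinone carbon, both electrophiles, are joined as C4–C4a. The closest known reaction type is the photo-Friedel–Crafts acylation of 1,4-quinones by aldehydes, a C-acylation that has been run with alkyl, aryl and α,β-unsaturated aldehydes and is applied here to an ynal. Ring C is then closed by acid-promoted 6-endo-dig oxa-Michael addition of the hydroquinone OH ortho to the ketone onto the ynone, a known cyclisation of o-hydroxyaryl ynones in which 5-exo closure to an aurone is disfavoured because positive charge builds up on the aryl-bearing alkyne carbon. No stereocentre is formed. Regiochemistry needs no control: the two CH carbons of 6 are equivalent, and in 7 only the OH para to the future O6 is ortho to the carbonyl, the other being flanked by two methoxy groups, so the 5,6,7-pattern is fixed and the 5,7,8-isomer cannot form. The chemoselectivity needed, hydrogen abstraction from CHO in preference to cycloaddition or electron transfer with the alkyne and to attack on the side chains, should follow from the weak formyl C–H bond, from the alkyne being conjugated to CHO and attached to an acyloxy-substituted ring, and from methoxy and tert-butyl groups offering no weak C–H bond.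

**Step 4**
Reactants: 8 4-(6-hydroxy-5,7-dimethoxy-4-oxo-4H-chromen-2-yl)-1,2-phenylene bis(2,2-dimethylpropanoate)
Product: 9 4-(5,6,7-trihydroxy-4-oxo-4H-chromen-2-yl)-1,2-phenylene bis(2,2-dimethylpropanoate)
Conditions: BBr3 (5 equiv), CH2Cl2, −78 → 0 °C, 3 h; ice-water, EtOAc
Reagents that add atoms: none
Why: Lewis-acid cleavage of aryl methyl ethers, in which the 5-OMe is activated by chelation to the C4 carbonyl and the 7-OMe by the neighbouring 6-O–BBr2 group (cyclic borate), so both should leave at or below 0 °C, where aryl pivalates, which offer bromide no alkyl carbon, should stay, and the cold non-protic work-up avoids Wessely–Moser isomerisation; no stereocentre.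

**Step 5**
Reactants: 9 4-(5,6,7-trihydroxy-4-oxo-4H-chromen-2-yl)-1,2-phenylene bis(2,2-dimethylpropanoate)
Product: 10 disodium 2-[3,4-bis(2,2-dimethylpropanoyloxy)phenyl]-5-hydroxy-4-oxo-4H-chromene-6,7-diyl bis(sulfate)
Conditions: SO3·pyridine (8 equiv), DMF, 45 °C, 16 h, argon; aq NaHCO3 to pH 7.5; Sephadex LH-20 (MeOH–H2O)
Reagents that add atoms: sulfur trioxide–pyridine complex, O=S(=O)([O-])[n+]1ccccc1; sodium hydrogen carbonate, [Na+].OC(=O)[O-]
Why: Phenol O-sulfation with an SO3–amine complex, in which the acidic 7-OH and the 6-OH react while the 5-OH, hydrogen-bonded to the C4 carbonyl, is the one flavone phenol that normally survives exhaustive sulfation, and ring B has no free OH; no stereocentre.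

**Step 6**
Reactants: 10 disodium 2-[3,4-bis(2,2-dimethylpropanoyloxy)phenyl]-5-hydroxy-4-oxo-4H-chromene-6,7-diyl bis(sulfate)
Product: 12 6-hydroxyluteolin 6,7-disulfate (target), via disodium salt 11 (not isolated)
Conditions: NaOMe (4.5 equiv), MeOH, 0 → 23 °C, argon; 1 M HCl to pH 2, 0 °C; C18 cartridge (cold 0.01 M HCl, then H2O, then MeOH–H2O), freeze-dry, store at −20 °C
Reagents that add atoms: none
Why: Zemplén-type transesterification of the two aryl pivalates by methoxide, to which aryl sulfate monoester anions are inert, then cold protonation and immediate desalting so that the free acid is isolated before acid solvolysis of the sulfates sets in; no stereocentre.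

## Compound list

1 | 4-bromocatechol, 4-bromobenzene-1,2-diol | Oc1ccc(Br)cc1O | starting material
2 | 4-bromo-1,2-phenylene bis(2,2-dimethylpropanoate) | CC(C)(C)C(=O)Oc1ccc(Br)cc1OC(=O)C(C)(C)C | intermediate
3 | 3,3-diethoxyprop-1-yne | C#CC(OCC)OCC | starting material
4 | 4-(3,3-diethoxyprop-1-yn-1-yl)-1,2-phenylene bis(2,2-dimethylpropanoate) (not isolated) | CCOC(OCC)C#Cc1ccc(OC(=O)C(C)(C)C)c(OC(=O)C(C)(C)C)c1 | intermediate
5 | 4-(3-oxoprop-1-yn-1-yl)-1,2-phenylene bis(2,2-dimethylpropanoate) | O=CC#Cc1ccc(OC(=O)C(C)(C)C)c(OC(=O)C(C)(C)C)c1 | intermediate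
6 | 2,6-dimethoxy-1,4-benzoquinone, 2,6-dimethoxycyclohexa-2,5-diene-1,4-dione | COC1=CC(=O)C=C(OC)C1=O | starting material
7 | 4-[3-(3,6-dihydroxy-2,4-dimethoxyphenyl)-3-oxoprop-1-yn-1-yl]-1,2-phenylene bis(2,2-dimethylpropanoate) (not isolated) | COc1cc(O)c(C(=O)C#Cc2ccc(OC(=O)C(C)(C)C)c(OC(=O)C(C)(C)C)c2)c(OC)c1O | intermediate
8 | 4-(6-hydroxy-5,7-dimethoxy-4-oxo-4H-chromen-2-yl)-1,2-phenylene bis(2,2-dimethylpropanoate), achiral | COc1cc2oc(-c3ccc(OC(=O)C(C)(C)C)c(OC(=O)C(C)(C)C)c3)cc(=O)c2c(OC)c1O | intermediate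
9 | 4-(5,6,7-trihydroxy-4-oxo-4H-chromen-2-yl)-1,2-phenylene bis(2,2-dimethylpropanoate) | CC(C)(C)C(=O)Oc1ccc(-c2cc(=O)c3c(O)c(O)c(O)cc3o2)cc1OC(=O)C(C)(C)C | intermediate
10 | disodium 2-[3,4-bis(2,2-dimethylpropanoyloxy)phenyl]-5-hydroxy-4-oxo-4H-chromene-6,7-diyl bis(sulfate) | CC(C)(C)C(=O)Oc1ccc(-c2cc(=O)c3c(O)c(OS(=O)(=O)[O-])c(OS(=O)(=O)[O-])cc3o2)cc1OC(=O)C(C)(C)C.[Na+].[Na+] | intermediate
11 | disodium 2-(3,4-dihydroxyphenyl)-5-hydroxy-4-oxo-4H-chromene-6,7-diyl bis(sulfate) (not isolated) | O=c1cc(-c2ccc(O)c(O)c2)oc2cc(OS(=O)(=O)[O-])c(OS(=O)(=O)[O-])c(O)c12.[Na+].[Na+] | intermediate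
12 | 6-hydroxyluteolin 6,7-disulfate, 2-(3,4-dihydroxyphenyl)-5-hydroxy-4-oxo-4H-chromene-6,7-diyl bis(hydrogen sulfate), achiral | O=c1cc(-c2ccc(O)c(O)c2)oc2cc(OS(=O)(=O)O)c(OS(=O)(=O)O)c(O)c12 | target

**Total steps:** 6. **Longest linear sequence:** 6 steps (1 → 2 → 5 → 8 → 9 → 10 → 12); compounds 3 and 6 are bought.

**Steps most likely to fail**

**Step 3 (photoacylation and ring closure).** The radical pair may couple at oxygen to give a hydroquinone monoester, or the excited quinone may add to the alkyne or simply be photoreduced, so that little C-acyl product forms. The fallback is a thermal, palladium-catalysed carbonylative union; it sets out from bromide 2 and comes back to the route at 9. Bromide 2 would be coupled with ethynyltrimethylsilane (PdCl2(PPh3)2, CuI, Et3N) to 4-[(trimethylsilyl)ethynyl]-1,2-phenylene bis(2,2-dimethylpropanoate) F1, which would be desilylated (AgNO3 10 mol%, acetone–H2O) to 4-ethynyl-1,2-phenylene bis(2,2-dimethylpropanoate) F2. Commercial 3,4,5-trimethoxyphenol would be iodinated (NIS, MeCN, 0 °C) at one of its two equivalent ortho carbons to 2-iodo-3,4,5-trimethoxyphenol F3. Carbonylative Sonogashira coupling of the alkyne and the iodophenol (CO 1 atm, PdCl2(PPh3)2, Et3N, THF) would give 4-[3-(6-hydroxy-2,3,4-trimethoxyphenyl)-3-oxoprop-1-yn-1-yl]-1,2-phenylene bis(2,2-dimethylpropanoate) F4. This ynone would be closed with TfOH as in step 3 to 4-(5,6,7-trimethoxy-4-oxo-4H-chromen-2-yl)-1,2-phenylene bis(2,2-dimethylpropanoate) F5, and BBr3 would remove all three methyl groups to reach 9.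

**Step 4 (demethylation).** The Lewis acid may also cleave the aryl esters, or the 7-methyl ether may resist at the low temperature the esters require. The fallback carries ring A as benzyl ethers that leave by hydrogenolysis; the union is made thermally, because benzyloxy groups on an excited quinone would be open to intramolecular hydrogen abstraction. It sets out from bromide 2, through alkyne F2 made as above, and comes back at 9. Commercial 3,4,5-tris(benzyloxy)benzaldehyde would be oxidised (Baeyer–Villiger, mCPBA) to 3,4,5-tris(benzyloxy)phenyl formate F6, which would be methanolysed (K2CO3, MeOH) to 3,4,5-tris(benzyloxy)phenol F7 and iodinated (NIS) to 3,4,5-tris(benzyloxy)-2-iodophenol F8. Carbonylative coupling of this iodophenol with alkyne F2 and CO as above would give 4-{3-[2,3,4-tris(benzyloxy)-6-hydroxyphenyl]-3-oxoprop-1-yn-1-yl}-1,2-phenylene bis(2,2-dimethylpropanoate) F9. A DMAP-catalysed 6-endo closure (DMAP 20 mol%, DMF), chosen because it spares benzyl ethers, would give 4-[5,6,7-tris(benzyloxy)-4-oxo-4H-chromen-2-yl]-1,2-phenylene bis(2,2-dimethylpropanoate) F10. H2 over 10% Pd/C (EtOAc–THF) would then free the three ring-A hydroxyls without touching the esters and give 9.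

**Step 5 (double sulfation).** Sulfation may stop at the 7-monosulfate, because the 6-OH is flanked on both sides and the first sulfate puts a negative charge next to it, while forcing conditions may begin to sulfate the 5-OH. The fallback introduces the sulfates as neutral diesters; it sets out from 9 and comes back at 10. 2,2,2-Trichloroethyl chlorosulfate (2.4 equiv), Et3N and DMAP in THF at 0 °C would give 4-{5-hydroxy-4-oxo-6,7-bis[(2,2,2-trichloroethoxy)sulfonyloxy]-4H-chromen-2-yl}-1,2-phenylene bis(2,2-dimethylpropanoate) F11, which can be purified on silica. Zn dust with HCO2NH4 in MeOH would unmask both sulfates under neutral conditions, and exchange of ammonium for sodium (aq NaHCO3, then Sephadex LH-20) would give 10.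

## Further compounds

F1 | step 3 | 4-[(trimethylsilyl)ethynyl]-1,2-phenylene bis(2,2-dimethylpropanoate) | C[Si](C)(C)C#Cc1ccc(OC(=O)C(C)(C)C)c(OC(=O)C(C)(C)C)c1
F2 | step 3 | 4-ethynyl-1,2-phenylene bis(2,2-dimethylpropanoate) | C#Cc1ccc(OC(=O)C(C)(C)C)c(OC(=O)C(C)(C)C)c1
F3 | step 3 | 2-iodo-3,4,5-trimethoxyphenol | COc1cc(O)c(I)c(OC)c1OC
F4 | step 3 | 4-[3-(6-hydroxy-2,3,4-trimethoxyphenyl)-3-oxoprop-1-yn-1-yl]-1,2-phenylene bis(2,2-dimethylpropanoate) | COc1cc(O)c(C(=O)C#Cc2ccc(OC(=O)C(C)(C)C)c(OC(=O)C(C)(C)C)c2)c(OC)c1OC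
F5 | step 3 | 4-(5,6,7-trimethoxy-4-oxo-4H-chromen-2-yl)-1,2-phenylene bis(2,2-dimethylpropanoate) | COc1cc2oc(-c3ccc(OC(=O)C(C)(C)C)c(OC(=O)C(C)(C)C)c3)cc(=O)c2c(OC)c1OC
F6 | step 4 | 3,4,5-tris(benzyloxy)phenyl formate | O=COc1cc(OCc2ccccc2)c(OCc2ccccc2)c(OCc2ccccc2)c1
F7 | step 4 | 3,4,5-tris(benzyloxy)phenol | Oc1cc(OCc2ccccc2)c(OCc2ccccc2)c(OCc2ccccc2)c1
F8 | step 4 | 3,4,5-tris(benzyloxy)-2-iodophenol | Oc1cc(OCc2ccccc2)c(OCc2ccccc2)c(OCc2ccccc2)c1I
F9 | step 4 | 4-{3-[2,3,4-tris(benzyloxy)-6-hydroxyphenyl]-3-oxoprop-1-yn-1-yl}-1,2-phenylene bis(2,2-dimethylpropanoate) | Oc1cc(OCc2ccccc2)c(OCc2ccccc2)c(OCc2ccccc2)c1C(=O)C#Cc1ccc(OC(=O)C(C)(C)C)c(OC(=O)C(C)(C)C)c1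
F10 | step 4 | 4-[5,6,7-tris(benzyloxy)-4-oxo-4H-chromen-2-yl]-1,2-phenylene bis(2,2-dimethylpropanoate) | CC(C)(C)C(=O)Oc1ccc(-c2cc(=O)c3c(OCc4ccccc4)c(OCc4ccccc4)c(OCc4ccccc4)cc3o2)cc1OC(=O)C(C)(C)C
F11 | step 5 | 4-{5-hydroxy-4-oxo-6,7-bis[(2,2,2-trichloroethoxy)sulfonyloxy]-4H-chromen-2-yl}-1,2-phenylene bis(2,2-dimethylpropanoate) | CC(C)(C)C(=O)Oc1ccc(-c2cc(=O)c3c(O)c(OS(=O)(=O)OCC(Cl)(Cl)Cl)c(OS(=O)(=O)OCC(Cl)(Cl)Cl)cc3o2)cc1OC(=O)C(C)(C)C
A1 | direct plan | luteolin, 2-(3,4-dihydroxyphenyl)-5,7-dihydroxy-4H-chromen-4-one | O=c1cc(-c2ccc(O)c(O)c2)oc2cc(O)cc(O)c12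
A2 | direct plan | 3',4'-O-(diphenylmethylene)luteolin | O=c1cc(-c2ccc3OC(c4ccccc4)(c4ccccc4)Oc3c2)oc2cc(O)cc(O)c12
A3 | direct plan | tetrabutylammonium 2-(2,2-diphenyl-1,3-benzodioxol-5-yl)-5-hydroxy-4-oxo-4H-chromen-7-yl sulfate | O=c1cc(-c2ccc3OC(c4ccccc4)(c4ccccc4)Oc3c2)oc2cc(OS(=O)(=O)[O-])cc(O)c12.CCCC[N+](CCCC)(CCCC)CCCC
A4 | direct plan | bis(tetrabutylammonium) 2-(2,2-diphenyl-1,3-benzodioxol-5-yl)-5-hydroxy-4-oxo-4H-chromene-6,7-diyl bis(sulfate) | O=c1cc(-c2ccc3OC(c4ccccc4)(c4ccccc4)Oc3c2)oc2cc(OS(=O)(=O)[O-])c(OS(=O)(=O)[O-])c(O)c12.CCCC[N+](CCCC)(CCCC)CCCC.CCCC[N+](CCCC)(CCCC)CCCC
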